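**Retrosynthetic overview**
1. Target 8 ⇐ O-acetylation of the 8α-hydroxy acid 6 ⇐ saponification of methyl ester 5.
2. 5 ⇐ C11–C12 bond, made by a light-driven, nickel-catalysed doubly decarboxylative alkyl–alkyl coupling of carboxylate 4 (C11 radical) with redox-active ester 2 (C12 alkyl).
3. 4 ⇐ (+)-sclareolide 3, which supplies rings A and B and C5, C8, C9 and C10; 2 ⇐ (S)-methyl hydrogen 3-methylglutarate 1, which supplies C13.
4. No ring is formed in the route: both carbocycles are bought, and the lactone ring of 3 is only opened.

Assumption: (S)-methyl hydrogen 3-methylglutarate of high ee is taken as a purchasable building block, like its more common R antipode.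

**Step 1**
Reactants: 1 (S)-methyl hydrogen 3-methylglutarate
Product: 2 N-hydroxyphthalimide ester of 1 [1-(1,3-dioxoisoindolin-2-yl) 5-methyl (3R)-3-methylpentanedioate; same spatial arrangement as 1, the descriptor changes only by the priority rules]
Conditions: N-hydroxyphthalimide (1.05 equiv), DIC (1.1 equiv), DMAP (5 mol%), CH2Cl2, 0 to 23 °C, 3 h; filter, short silica plug
Reagents that add atoms: N-hydroxyphthalimide, ON1C(=O)c2ccccc2C1=O
Why: Steglich-type carbodiimide esterification of an unhindered acid; the stereocentre is β to both carbonyls and cannot epimerise, and the mild activation avoids exchange of the two acyl termini, which would erode the ee.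

**Step 2**
Reactants: 3 (+)-sclareolide; 2 N-hydroxyphthalimide ester of 1
Product: 5 methyl (13S)-8α-hydroxylabdan-15-oate (methyl labdanolate), via potassium hydroxy carboxylate 4 (not isolated)
Conditions: KOH (1.00 equiv), MeOH–H2O 4:1, 65 °C, 2 h, evaporate to dryness; then 2 (1.8 equiv, in three portions), NiCl2·glyme (10 mol%), 4,4′-di-tert-butyl-2,2′-bipyridine (15 mol%), 4CzIPN (2 mol%), MeCN–H2O 10:1, Ar, 450 nm LEDs, 25 °C, 24 h; aq. NH4Cl work-up
Reagents that add atoms: none
Why: Proposed new method: a redox-neutral, light-driven, nickel-catalysed doubly decarboxylative C(sp3)–C(sp3) cross-coupling of a free carboxylate with a redox-active ester, in which excited 4CzIPN (about +1.35 V against SCE) oxidises the carboxylate of 4 (formed by acyl–oxygen saponification of the lactone, so the C8–O bond is untouched) to the primary C11 radical with loss of CO2, the reduced photocatalyst (about −1.2 V, too weak to cleave 2 quickly by itself) returns nickel to the zerovalent state, zerovalent nickel transfers an electron to 2, which expels CO2 and phthalimide anion and leaves the C12 alkyl on divalent nickel, and capture of the C11 radical gives a dialkyl trivalent nickel that reductively eliminates the C11–C12 bond, so the two alkyl groups reach nickel by different elementary steps and the cross product is favoured; no stereocentre is formed and C9 and C13 only flank the new bond; the closest known reaction types are the nickel/photoredox decarboxylative coupling of carboxylic acids with alkyl bromides and the nickel-catalysed reductive couplings of N-hydroxyphthalimide esters.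

**Step 3**
Reactants: 5 methyl (13S)-8α-hydroxylabdan-15-oate
Product: 6 (13S)-8α-hydroxylabdan-15-oic acid (the structure assigned to labdanolic acid)
Conditions: LiOH·H2O (4 equiv), THF–MeOH–H2O 3:1:1, 45 °C, 6 h; then 1 M HCl to pH 3 at 0 °C
Reagents that add atoms: lithium hydroxide, [Li+].[OH-]
Why: Ordinary ester saponification of an unhindered methyl ester; the tertiary alcohol is inert to base and C13, being β to the carbonyl, cannot epimerise.

**Step 4**
Reactants: 6 (13S)-8α-hydroxylabdan-15-oic acid
Product: 8 (13S)-8α-acetoxylabdan-15-oic acid (target), via mixed acetic anhydride 7 (not isolated)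
Conditions: AcCl (6 equiv), N,N-dimethylaniline (8 equiv), CH2Cl2, 0 to 25 °C, 36 h; then H2O–THF–pyridine, 25 °C, 3 h
Reagents that add atoms: acetyl chloride, CC(=O)Cl
Why: O-acylation of the hindered tertiary 8α-hydroxyl with acetyl chloride and N,N-dimethylaniline (the standard method for the 8α-hydroxyl of sclareol-type labdanes) retains the C8 configuration because the C8–O bond is never broken, and the C15 mixed anhydride formed alongside is cleaved by pyridine-catalysed hydrolysis at its acetyl carbonyl while the tertiary acetate survives.

**Compound list**
1 | (S)-methyl hydrogen 3-methylglutarate [(3S)-5-methoxy-3-methyl-5-oxopentanoic acid] | OC(=O)C[C@H](C)CC(=O)OC | starting material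
2 | 1-(1,3-dioxoisoindolin-2-yl) 5-methyl (3R)-3-methylpentanedioate (N-hydroxyphthalimide ester of 1) | O=C(ON1C(=O)c2ccccc2C1=O)C[C@H](C)CC(=O)OC | intermediate
3 | (+)-sclareolide [(3aR,5aS,9aS,9bR)-3a,6,6,9a-tetramethyldecahydronaphtho[2,1-b]furan-2(1H)-one] | O=C3O[C@]1(C)CC[C@H]2C(C)(C)CCC[C@]2(C)[C@H]1C3 | starting material
4 | potassium 2-[(1R,2R,4aS,8aS)-2-hydroxy-2,5,5,8a-tetramethyldecahydronaphthalen-1-yl]acetate (potassium 8α-hydroxy-13,14,15,16-tetranorlabdan-12-oate) | O[C@]1(C)CC[C@H]2C(C)(C)CCC[C@]2(C)[C@H]1CC(=O)[O-].[K+] | intermediate
5 | methyl (13S)-8α-hydroxylabdan-15-oate [methyl (3S)-5-[(1R,2R,4aS,8aS)-2-hydroxy-2,5,5,8a-tetramethyldecahydronaphthalen-1-yl]-3-methylpentanoate] | O[C@]1(C)CC[C@H]2C(C)(C)CCC[C@]2(C)[C@H]1CC[C@H](C)CC(=O)OC | intermediate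
6 | (13S)-8α-hydroxylabdan-15-oic acid [(3S)-5-[(1R,2R,4aS,8aS)-2-hydroxy-2,5,5,8a-tetramethyldecahydronaphthalen-1-yl]-3-methylpentanoic acid] | O[C@]1(C)CC[C@H]2C(C)(C)CCC[C@]2(C)[C@H]1CC[C@H](C)CC(=O)O | intermediate
7 | acetic (13S)-8α-acetoxylabdan-15-oic anhydride | CC(=O)O[C@]1(C)CC[C@H]2C(C)(C)CCC[C@]2(C)[C@H]1CC[C@H](C)CC(=O)OC(C)=O | intermediate
8 | (13S)-8α-acetoxylabdan-15-oic acid [(3S)-5-[(1R,2R,4aS,8aS)-2-acetoxy-2,5,5,8a-tetramethyldecahydronaphthalen-1-yl]-3-methylpentanoic acid] | CC(=O)O[C@]1(C)CC[C@H]2C(C)(C)CCC[C@]2(C)[C@H]1CC[C@H](C)CC(=O)O | target

**Step count**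
Total steps: 4. Longest linear sequence: 4 steps (1 → 2 → 5 → 6 → 8); 3 steps from sclareolide 3.

**Steps most likely to fail, with fallbacks**

The most exposed step is the proposed coupling of step 2. Its likely failure modes are:
- acyl transfer from 2 to the carboxylate of 4, followed by relactonisation to 3;
- statistical homodimers if the radicals are not sorted at nickel;
- protodecarboxylation or β-hydride elimination at alkyl–nickel.

The fallback uses known chemistry, a mixed Kolbe electrolysis. It sets out from 3 and 1 (2 is not needed) and returns to the route at 5. Lactone 3 is opened to 4 with KOH exactly as in step 2. The salt is then electrolysed together with an excess of the free half-ester 1 (about 6 equiv, which also serves as proton reservoir) in methanol, in an undivided cell at a smooth platinum anode at high current density (about 0.15 A cm−2, 20–30 °C). Anodic decarboxylation of both carboxylates gives the C11 and C12 primary radicals at the electrode surface, and their cross-combination gives 5. The mixture is worked up with aqueous NH4Cl, unreacted 4 returns to 3, and 5 is separated from the symmetrical dimers by chromatography. Crossed Kolbe coupling of bicyclic terpenoid acids with half-esters of dicarboxylic acids is a long-established reaction type. This fallback makes no compound outside the list (F0).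

The second is step 4. The tertiary 8α-hydroxyl is hindered, forcing may cause elimination towards the C7 or C17 olefins, and the free carboxyl is carried through as an anhydride. The fallback keeps the carboxyl masked while the acetate is installed. It sets out from 5 and returns at 8. Ester 5 is acetylated with AcCl and N,N-dimethylaniline in CH2Cl2 to give methyl (13S)-8α-acetoxylabdan-15-oate F1. The methyl ester is then removed by SN2 dealkylation with LiI in refluxing ethyl acetate. Iodide attacks the O-methyl carbon, a pathway closed to the tertiary acetate, and acidification gives 8. Step 3 is then not needed.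

The third, and the least exposed, is step 1. The active ester 2 may hydrolyse partly on silica, or carry urea or carbodiimide into step 2, where residual carbodiimide would relactonise 4. The fallback dispenses with the redox-active ester. It sets out from 1 and returns at 5. Half-ester 1 is converted by decarboxylative bromination (Cristol–Firth variant of the Hunsdiecker reaction: HgO, Br2, CCl4, reflux) into methyl (3R)-4-bromo-3-methylbutanoate F2. The stereocentre is untouched, and only the descriptor changes. F2 is then coupled with 4 (from 3 and KOH) under the established nickel/photoredox conditions for carboxylic acids and primary alkyl bromides (NiCl2·glyme, 4,4′-dimethoxy-2,2′-bipyridine, Ir[dF(CF3)ppy]2(dtbbpy)PF6, MeCN–H2O, blue LEDs) to give 5.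

**Further compounds**
F0 | step 2 | none | none
F1 | step 4 | methyl (13S)-8α-acetoxylabdan-15-oate | CC(=O)O[C@]1(C)CC[C@H]2C(C)(C)CCC[C@]2(C)[C@H]1CC[C@H](C)CC(=O)OC
F2 | step 1 | methyl (3R)-4-bromo-3-methylbutanoate | BrC[C@H](C)CC(=O)OC
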